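In the 3,7-dioxabicyclo[3.3.0]octane core, each bridgehead carbon (C1, C5) carries an OH and a CH2–O arm (C8H2–O7, C4H2–O3). Each bridgehead is therefore a 2,2-disubstituted oxirane opened at its CH2 by the benzylic oxygen of the other half (O7 on C6, O3 on C2).
Key disconnection: cut O7–C8 (ring B) and O3–C4 (ring A) back to a 2,2'-bioxirane, then cut both tertiary C–O bonds back to the C2-symmetric (1S,4S)-2,3-dimethylenebutane-1,4-diol 9. In the forward sense, one carbinol-directed double epoxidation sets C1 and C5, then ring B and ring A close in the same flask.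
Diene diol 9 comes from ethylene and the (S,S)-ynediol 7 by enyne cross metathesis. Diol 7 comes from ynedione 6 by a double oxazaborolidine reduction that sets C2 and C6, and 6 comes from acetylene and two molecules of silylated vanillin.
End game: buffered fluoride removes both aryl silyl ethers.

Key step: step 6

Remark on the chemistry: the target SMILES is read as (1R,2S,5R,6S), cis-fused, with both aryl groups exo (cis to the neighbouring bridgehead OH). Ar = 4-(tert-butyldimethylsilyloxy)-3-methoxyphenyl and TBS = tert-butyldimethylsilyl. Ring A = C1–C2–O3–C4–C5 and ring B = C5–C6–O7–C8–C1, and the same atom labels are used for the open-chain precursors.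

Step 1
Reactants: 1 vanillin
Product: 2 4-(tert-butyldimethylsilyloxy)-3-methoxybenzaldehyde
Conditions: TBSCl, imidazole, DMF, rt
Reagents that add atoms: tert-butyldimethylsilyl chloride, CC(C)(C)[Si](C)(C)Cl
Why: Imidazole-promoted O-silylation of the only acidic OH masks the phenol against the Grignard reagent, MnO2, borane, the ruthenium carbene and the peroxide, and the group can later be removed by fluoride without touching benzylic ethers.

Step 2
Reactants: 2 4-(tert-butyldimethylsilyloxy)-3-methoxybenzaldehyde (2 equiv); 3 acetylene
Product: 5 1,4-bis(Ar)but-2-yne-1,4-diol (dl/meso mixture), via ethynylenedimagnesium dibromide 4 (not isolated)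
Conditions: C2H2 (1 equiv), EtMgBr (2 equiv), Et2O–THF, rt → reflux; then 2, 0 °C → rt; aq NH4Cl
Reagents that add atoms: acetylene (3), C#C
Why: Double deprotonation of acetylene gives the bis-Grignard reagent 4, whose two-fold 1,2-addition (Grignard addition) to the non-enolisable aldehyde builds the whole symmetric C4 core in one operation; the unselectively formed carbinol centres are erased in step 3.

Step 3
Reactants: 5 1,4-bis(Ar)but-2-yne-1,4-diol (dl/meso mixture)
Product: 6 1,4-bis(Ar)but-2-yne-1,4-dione
Conditions: activated MnO2 (excess), CH2Cl2, rt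
Reagents that add atoms: none
Why: MnO2 oxidation is selective for carbinols that are both benzylic and propargylic, and its neutral heterogeneous conditions spare the aryl silyl ethers and the electrophilic ynedione.

Step 4
Reactants: 6 1,4-bis(Ar)but-2-yne-1,4-dione
Product: 7 (1S,4S)-1,4-bis(Ar)but-2-yne-1,4-diol
Conditions: (S)-Me-CBS oxazaborolidine (50 mol % per C=O), BH3·SMe2, THF, −30 °C, slow addition of 6; MeOH quench; meso isomer removed by chromatography
Reagents that add atoms: none
Why: In this Corey–Bakshi–Shibata reduction each ketone binds the ring boron through the lone pair beside the slim linear alkynyl group and away from the aryl group, so the (S)-catalyst should give S at both carbinols (the sense of acetophenone to (R)-1-phenylethanol, with the descriptor changed because the internal alkynyl ranks above aryl); size-based discrimination is chosen because transfer-hydrogenation catalysts that rely on a CH/π contact would face two competing π-substituents, and one wrong-face delivery ends in the separable meso diol, so the enantiopurity of the C2 diol is upgraded statistically.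

Step 5
Reactants: 7 (1S,4S)-1,4-bis(Ar)but-2-yne-1,4-diol; 8 ethylene
Product: 9 (1S,4S)-1,4-bis(Ar)-2,3-dimethylenebutane-1,4-diol
Conditions: second-generation Grubbs catalyst RuCl2(=CHPh)(PCy3)(SIMes) (10 mol %), C2H4 (4 bar), CH2Cl2, 40 °C
Reagents that add atoms: ethylene (8), C=C
Why: In this ethylene–alkyne cross enyne metathesis the ruthenium methylidene adds to the internal alkyne, the ruthenacyclobutene opens to a vinylcarbene and ethylene methylenates it, so each alkyne carbon gains one CH2 while the former C≡C σ-bond becomes the C1–C5 bond; the carbene-ligated catalyst tolerates free propargylic hydroxyl groups, and the carbinol stereocentres take no part.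

Step 6
Reactants: 9 (1S,4S)-1,4-bis(Ar)-2,3-dimethylenebutane-1,4-diol
Product: 12 (1R,2S,5R,6S)-2,6-bis(Ar)-3,7-dioxabicyclo[3.3.0]octane-1,5-diol, via bis-oxirane 10 (not isolated), via spiro-oxirane triol 11 (not isolated)
Conditions: VO(acac)2 (10 mol %), t-BuOOH (5.5 M in decane, 2.4 equiv), CH2Cl2, 0 °C → rt, then 40 °C until 10 and 11 are consumed; aq Na2S2O3
Reagents that add atoms: tert-butyl hydroperoxide, CC(C)(C)OO
Why: Each allylic carbinol of 9 exchanges onto the pentavalent vanadium alkylperoxide formed from VO(acac)2 and t-BuOOH, and the bound peroxide oxygen passes to the adjacent 1,1-disubstituted alkene, which makes the C1–O and C5–O bonds and gives bis-oxirane 10; the closest known reactions are the erythro-selective vanadium-catalysed epoxidation of 2-substituted secondary allylic alcohols and the isomerisation of 3,4-epoxy alcohols to 3-hydroxytetrahydrofurans. C1 and C5 are controlled by the S carbinols C2 and C6: in the vanadate transition state (O–C–C=C dihedral of roughly 50°) the aryl group turns away from the bulky 2-substituent, here the whole other half, so A(1,2) strain leaves the face that places the new C–O bond erythro to the carbinol, which is R at both centres, and C2 symmetry makes the two events matched. The Lewis-acidic vanadium held between a carbinol oxygen and the neighbouring oxirane oxygen then activates that oxirane at its unhindered CH2, the site at which metal-bound 2-substituted 2,3-epoxy alcohols are known to be opened, and the benzylic OH of the other half attacks there in an SN2 manner at a non-stereogenic carbon. Ring B (O7–C8) closes first to give 11 and ring A (O3–C4) second, each by a formally 5-endo opening of a 3,4-epoxy alcohol, which is geometrically accessible because the backside of the CH2–O bond lies about 120° from the oxirane C–C bond, close to the angle of a five-membered transition state. The step needs CH2 over quaternary-carbon attack, cross-half over own-half attack and allylic over homoallylic oxygen delivery: 4-exo attack would have to occur at a fully substituted carbon, own-half attack would give an oxetane or a Payne shift that neutral conditions do not promote, and the allylic vanadate transfers oxygen faster than the homoallylic one. No bond to C1, C2, C5 or C6 is broken once it is set, only the cis-fused bicycle with both aryl groups exo can result, and if ring B closes before the second epoxidation the new tertiary C1–OH directs oxygen to the same face of the remaining exocyclic alkene, so both orders converge on 12.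

Step 7
Reactants: 12 (1R,2S,5R,6S)-2,6-bis(Ar)-3,7-dioxabicyclo[3.3.0]octane-1,5-diol
Product: 13 (1R,2S,5R,6S)-2,6-bis(4-hydroxy-3-methoxyphenyl)-3,7-dioxabicyclo[3.3.0]octane-1,5-diol (target)
Conditions: Bu4NF, AcOH (2.5 equiv each), THF, 0 °C
Reagents that add atoms: none
Why: Fluoride-induced desilylation cleaves both aryl silyl ethers through Si–F bond formation, and the acetic acid buffer keeps the phenols protonated so that no para-quinone methide can form by expulsion of a benzylic ring oxygen, which leaves C2 and C6 untouched.

Compound list
1 | vanillin (4-hydroxy-3-methoxybenzaldehyde) | COc1cc(C=O)ccc1O | starting material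
2 | 4-(tert-butyldimethylsilyloxy)-3-methoxybenzaldehyde | COc1cc(C=O)ccc1O[Si](C)(C)C(C)(C)C | intermediate
3 | acetylene | C#C | starting material
4 | ethynylenedimagnesium dibromide (not isolated) | Br[Mg]C#C[Mg]Br | intermediate
5 | 1,4-bis[4-(tert-butyldimethylsilyloxy)-3-methoxyphenyl]but-2-yne-1,4-diol, dl/meso mixture | COc1cc(C(O)C#CC(O)c2ccc(O[Si](C)(C)C(C)(C)C)c(OC)c2)ccc1O[Si](C)(C)C(C)(C)C | intermediate
6 | 1,4-bis[4-(tert-butyldimethylsilyloxy)-3-methoxyphenyl]but-2-yne-1,4-dione | COc1cc(C(=O)C#CC(=O)c2ccc(O[Si](C)(C)C(C)(C)C)c(OC)c2)ccc1O[Si](C)(C)C(C)(C)C | intermediate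
7 | (1S,4S)-1,4-bis[4-(tert-butyldimethylsilyloxy)-3-methoxyphenyl]but-2-yne-1,4-diol | COc1cc([C@H](O)C#C[C@@H](O)c2ccc(O[Si](C)(C)C(C)(C)C)c(OC)c2)ccc1O[Si](C)(C)C(C)(C)C | intermediate
8 | ethylene | C=C | starting material
9 | (1S,4S)-1,4-bis[4-(tert-butyldimethylsilyloxy)-3-methoxyphenyl]-2,3-dimethylenebutane-1,4-diol | COc1cc([C@H](O)C(=C)C(=C)[C@@H](O)c2ccc(O[Si](C)(C)C(C)(C)C)c(OC)c2)ccc1O[Si](C)(C)C(C)(C)C | intermediate
10 | (S,S)-[(2R,2'R)-2,2'-bioxirane-2,2'-diyl]bis{[4-(tert-butyldimethylsilyloxy)-3-methoxyphenyl]methanol}, erythro at both halves (not isolated) | COc1cc([C@H](O)[C@]2(CO2)[C@@]3(CO3)[C@@H](O)c4ccc(O[Si](C)(C)C(C)(C)C)c(OC)c4)ccc1O[Si](C)(C)C(C)(C)C | intermediate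
11 | (3R,4S,7R)-4-Ar-7-[(S)-Ar(hydroxy)methyl]-1,5-dioxaspiro[2.4]heptan-7-ol, ring B closed and the oxirane on C5 intact (not isolated) | COc1cc([C@H](O)[C@]2(O)CO[C@@H](c4ccc(O[Si](C)(C)C(C)(C)C)c(OC)c4)[C@]23CO3)ccc1O[Si](C)(C)C(C)(C)C | intermediate
12 | (1R,2S,5R,6S)-2,6-bis[4-(tert-butyldimethylsilyloxy)-3-methoxyphenyl]-3,7-dioxabicyclo[3.3.0]octane-1,5-diol | COc1cc([C@@H]2OC[C@@]3(O)[C@H](c4ccc(O[Si](C)(C)C(C)(C)C)c(OC)c4)OC[C@@]23O)ccc1O[Si](C)(C)C(C)(C)C | intermediate
13 | (1R,2S,5R,6S)-2,6-bis(4-hydroxy-3-methoxyphenyl)-3,7-dioxabicyclo[3.3.0]octane-1,5-diol (CNP0307425.1) | COc1cc([C@@H]2OC[C@@]3(O)[C@H](c4ccc(O)c(OC)c4)OC[C@@]23O)ccc1O | target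

Total step count: 7. Longest linear sequence: 7 steps (1 → 13).

Steps most likely to fail

Step 6.
- **What may go wrong:** facial control may erode at the second alkene through competing homoallylic delivery. The benzylic allylic carbinols may be oxidised to enones. The vinyl-oxirane stage may rearrange under Lewis acid, or the sequence may stall before ring closure.
- **Fallback:** it sets out from 9 and returns at 12, and it separates the two events and adds reagent control. A stoichiometric Katsuki–Sharpless epoxidation (Ti(OiPr)4, L-(+)-diisopropyl tartrate, t-BuOOH, 4 Å molecular sieves, CH2Cl2, −20 °C) is the matched case, because an S carbinol ranked OH > alkenyl > aryl is the fast-reacting, erythro-selective partner of the L-(+)-tartrate. Bis-oxirane 10 is isolated this time.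
- **Ring closure in the fallback:** a halide relay is used. MgI2 in THF–toluene (rt → 60 °C) opens each oxirane at its CH2 to give (1S,2R,3R,4S)-1,4-bis(Ar)-2,3-bis(iodomethyl)butane-1,2,3,4-tetrol F1. In F1 the benzylic oxygen of the other half displaces iodide in a 5-exo-tet closure. Reclosure to the oxirane is degenerate, so the material should funnel to 12.

Step 5.
- **What may go wrong:** the two free carbinols may chelate and sequester the ruthenium vinylcarbene. Addition to the hindered internal alkyne may be slow. Ruthenium hydride species may isomerise the allylic alcohol product.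
- **Fallback:** it sets out from 7 and returns at 9, and it takes the carbinols out of play. Acetylation (Ac2O, pyridine, DMAP, CH2Cl2) gives (1S,4S)-1,4-bis(Ar)but-2-yne-1,4-diyl diacetate F2, which belongs to the diester class of but-2-yne-1,4-diol derivatives on which the ethylene reaction is best established.
- **Return to the route:** metathesis of F2 with ethylene (same catalyst, toluene, 80 °C) gives (1S,4S)-1,4-bis(Ar)-2,3-dimethylenebutane-1,4-diyl diacetate F3. Reductive deacetylation with i-Bu2AlH (CH2Cl2, −78 °C) spares the aryl silyl ethers and releases 9.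

Step 4.
- **What may go wrong:** uncatalysed borane reduction of the very electrophilic ynedione may lower the enantiopurity and raise the meso share. Hydroboration or conjugate reduction of the triple bond may also compete.
- **Fallback:** it sets out from 2 and returns at 7, bypassing 5 and 6, and it sets the carbinols by enantioselective C–C bond formation. Zinc-catalysed alkynylation of 2 with trimethylsilylacetylene (Me2Zn, ProPhenol ligand of the enantiomer that adds to the Re face, toluene) gives (S)-1-Ar-3-(trimethylsilyl)prop-2-yn-1-ol F4.
- **Return to the route:** silver-catalysed C-desilylation (AgNO3, aqueous acetone) leaves the aryl silyl ether intact and gives (R)-1-Ar-prop-2-yn-1-ol F5. The spatial arrangement is unchanged, and the descriptor changes only because ethynyl ranks below aryl. A second addition under the same catalyst, F5 to 2 with one further equivalent of Me2Zn to hold the carbinol as its zinc alkoxide, gives 7. The meso diastereomer from any mismatch is removed by chromatography.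

Further compounds
F1 | step 6 | (1S,2R,3R,4S)-1,4-bis[4-(tert-butyldimethylsilyloxy)-3-methoxyphenyl]-2,3-bis(iodomethyl)butane-1,2,3,4-tetrol | COc1cc([C@H](O)[C@](O)(CI)[C@@](O)(CI)[C@@H](O)c2ccc(O[Si](C)(C)C(C)(C)C)c(OC)c2)ccc1O[Si](C)(C)C(C)(C)C
F2 | step 5 | (1S,4S)-1,4-bis[4-(tert-butyldimethylsilyloxy)-3-methoxyphenyl]but-2-yne-1,4-diyl diacetate | COc1cc([C@H](OC(C)=O)C#C[C@@H](OC(C)=O)c2ccc(O[Si](C)(C)C(C)(C)C)c(OC)c2)ccc1O[Si](C)(C)C(C)(C)C
F3 | step 5 | (1S,4S)-1,4-bis[4-(tert-butyldimethylsilyloxy)-3-methoxyphenyl]-2,3-dimethylenebutane-1,4-diyl diacetate | COc1cc([C@H](OC(C)=O)C(=C)C(=C)[C@@H](OC(C)=O)c2ccc(O[Si](C)(C)C(C)(C)C)c(OC)c2)ccc1O[Si](C)(C)C(C)(C)C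
F4 | step 4 | (S)-1-[4-(tert-butyldimethylsilyloxy)-3-methoxyphenyl]-3-(trimethylsilyl)prop-2-yn-1-ol | COc1cc([C@H](O)C#C[Si](C)(C)C)ccc1O[Si](C)(C)C(C)(C)C
F5 | step 4 | (R)-1-[4-(tert-butyldimethylsilyloxy)-3-methoxyphenyl]prop-2-yn-1-ol | COc1cc([C@H](O)C#C)ccc1O[Si](C)(C)C(C)(C)C
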